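**Plan**

- Enabling feature: the non-aromatic ring is the enol form of a 2-acylcyclohexane-1,3,5-trione. Its six ring carbons plus the butanoyl C=O are a folded 3,5,7-triketo acid chain, the C(CH3)2 carbon sits between two carbonyls (no enolisation there, no aromatising aldol), and the ring carbonyl next to the CH2-bridged carbon can be tied to an ortho-hydroxyl of the aryl ring as a six-membered aryl lactone.
- Retrosynthesis: cut the ring bond between the butanoyl-bearing carbon and that ring carbonyl (intramolecular Claisen on the lactone, a chroman-2-one). Then cut C3=C4 of the corresponding coumarin (Knoevenagel) into an aryl aldehyde and a β-keto ester whose remote 1,3-diketone is masked as an isoxazole (nitrile oxide/alkyne cycloaddition, ester Claisen).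
- Forward order: isoxazole ring (mask), then β-keto ester; aryl aldehyde by ortho-demethylation and C-acylation; coumarin ring (temporary) by condensation; hydrogenation saturates the coumarin and unmasks the diketone; the Claisen step closes the carbocycle and opens the lactone in one event, so the unsymmetrical methylene bridge is in place before the ring exists.
- Stereochemistry: the target has no stereocentre; the single racemic centre of the lactone intermediates becomes sp2 in the key step.

Key step: step 7

Assumption: in step 5 the lactone is taken to close through the hydroxyl para to the butanoyl group (the one not hydrogen-bonded to the ketone); closure through the other hydroxyl would give a regioisomeric lactone that step 7 opens to the same product.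

**Route**

Step 1
Reactants: 1 butanal oxime; 2 methyl 2,2-dimethylbut-3-ynoate
Product: 5 methyl 2-methyl-2-(3-propyl-1,2-oxazol-5-yl)propanoate, via hydroximoyl chloride 3 (not isolated), via nitrile oxide 4 (not isolated)
Conditions: NCS, DMF, rt; then 2, Et3N (slow addition), CH2Cl2, 0 °C → rt
Reagents that add atoms: none
Why: Huisgen 1,3-dipolar cycloaddition of a nitrile oxide (made by chlorination of the oxime and dehydrochlorination) with a terminal alkyne; steric and frontier-orbital control should place the oxygen on the substituted alkyne carbon and give the 3,5-disubstituted isoxazole, a base-stable masked 1,3-diketone.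

Step 2
Reactants: 5 methyl 2-methyl-2-(3-propyl-1,2-oxazol-5-yl)propanoate; 6 methyl acetate
Product: 7 methyl 4-methyl-3-oxo-4-(3-propyl-1,2-oxazol-5-yl)pentanoate
Conditions: 6 (3 equiv), LiN(i-Pr)2 (3 equiv), THF, −78 °C; then 5, −78 → −30 °C; aq. HCl
Reagents that add atoms: none
Why: Crossed Claisen condensation: 5 has no α-hydrogen and can only accept the preformed lithium enolate of 6, the product is protected in the flask as its β-keto ester enolate, and the isoxazole should not be metalated by an ester enolate at low temperature.

Step 3
Reactants: 8 2,4,6-trimethoxybenzaldehyde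
Product: 9 2,6-dihydroxy-4-methoxybenzaldehyde
Conditions: AlCl3 (4 equiv), CH2Cl2, 0 °C → reflux; ice, aq. HCl
Reagents that add atoms: none
Why: Chelation-directed Lewis acid ether cleavage: AlCl3 bound to the formyl oxygen should cleave only the two flanking ortho-methoxy groups (six-membered aluminium chelates), so the para-methoxy group is kept and the symmetrical 2,6-diol results.

Step 4
Reactants: 9 2,6-dihydroxy-4-methoxybenzaldehyde; 10 butanoyl chloride
Product: 11 3-butanoyl-2,6-dihydroxy-4-methoxybenzaldehyde
Conditions: 10 (1.2 equiv), AlCl3 (3.5 equiv), PhNO2, 0 °C → rt; ice, aq. HCl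
Reagents that add atoms: none
Why: Friedel–Crafts C-acylation (directly or by O-acylation and Fries shift) of a ring that still carries three oxygen donors, as in the formation of 2,4-diacylphloroglucinols; the two open positions are equivalent by symmetry, so only one regioisomer can form, and nitrobenzene-moderated AlCl3 at room temperature should spare the remaining methyl ether.

Step 5
Reactants: 11 3-butanoyl-2,6-dihydroxy-4-methoxybenzaldehyde; 7 methyl 4-methyl-3-oxo-4-(3-propyl-1,2-oxazol-5-yl)pentanoate
Product: 13 6-butanoyl-5-hydroxy-7-methoxy-3-[2-methyl-2-(3-propyl-1,2-oxazol-5-yl)propanoyl]-2H-chromen-2-one, via Knoevenagel adduct 12 (not isolated)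
Conditions: piperidine (20 mol%), AcOH (20 mol%), EtOH, reflux
Reagents that add atoms: none
Why: Knoevenagel condensation followed by lactonisation, the classical coumarin synthesis from a salicylaldehyde and a β-keto ester; the β-keto ester CH2 is the only active methylene because the remote 1,3-diketone is locked in the isoxazole, and the aldehyde should react in preference to the chelated, hindered aryl ketone.

Step 6
Reactants: 13 6-butanoyl-5-hydroxy-7-methoxy-3-[2-methyl-2-(3-propyl-1,2-oxazol-5-yl)propanoyl]-2H-chromen-2-one
Product: 16 6-butanoyl-3-(2,2-dimethyl-3,5-dioxooctanoyl)-5-hydroxy-7-methoxy-3,4-dihydro-2H-chromen-2-one (racemic), via dihydrocoumarin isoxazole 14 (not isolated), via enaminone lactone 15 (not isolated)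
Conditions: H2 (1 atm), Pd/C (10 wt%), THF, rt; filter; then 1 M aq. HCl, THF, 0 °C → rt
Reagents that add atoms: water, O
Why: Heterogeneous hydrogenation should saturate the electron-poor C3=C4 bond of the 3-acylcoumarin and cleave the weak N–O bond of the isoxazole to the Z-enaminone (the standard isoxazole unmasking), and brief cold aqueous acid hydrolyses this vinylogous amide to the 1,3-diketone while the chelated aryl ketone and the aryl lactone stay intact; the new centre at C3 forms racemic and is erased in step 7.

Step 7
Reactants: 16 6-butanoyl-3-(2,2-dimethyl-3,5-dioxooctanoyl)-5-hydroxy-7-methoxy-3,4-dihydro-2H-chromen-2-one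
Product: 17 2-butanoyl-6-[(3-butanoyl-2,6-dihydroxy-4-methoxyphenyl)methyl]-3,5-dihydroxy-4,4-dimethylcyclohexa-2,5-dien-1-one (the target)
Conditions: DBU (2.2 equiv), DMAP (10 mol%), MeCN, 0 °C → rt; then cold 1 M aq. HCl
Reagents that add atoms: none
Why: DBU removes a proton from the C4 methylene of the 2,2-dimethyl-3,5-dioxooctanoyl chain (the most acidic C–H of 16) and the diketone enolate carbon adds to the lactone carbonyl, an aryl ester further activated by its α-keto group; collapse of the tetrahedral intermediate expels the ring oxygen as the phenoxide that is the free ortho-hydroxyl of the target, and the new 2-acyl-1,3,5-trione is at once deprotonated to its delocalised anion, so the step is an irreversible isomerisation that splits nothing off. The closest known reaction type is the intramolecular Claisen (Dieckmann-type) condensation of 3,5,7-triketo esters to acylphloroglucinols, the laboratory counterpart of the biosynthetic folding of a tetraketide, together with acyl transfer from aryl esters to 1,3-diones. The carbocycle closes in a 6-(enolexo)-exo-trig mode while the six-membered lactone ring opens. No stereocentre is formed, and the racemic centre at C3 of 16 becomes sp2. The selectivity needed is carbon- over oxygen-acylation and Claisen over aldol: with about two equivalents of base the anionic sites are the chelated phenol and the diketone methylene, so the nucleophile is the diketone carbon and the lactone stays a neutral electrophile, whereas an aldol closure would need the less acidic lactone C3–H ionised and a non-enolised ketone; O-acylated alternatives remain activated esters that the phenoxide or DMAP reopens, and C(CH3)2 between the two ketones rules out any other enolate or an aromatisation. A non-nucleophilic amidine base at room temperature should avoid retro-Claisen cleavage at the quaternary carbon and exchange at the methylene bridge.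

**Compound list**

1 | butanal oxime (E/Z mixture) | CCCC=NO | starting material
2 | methyl 2,2-dimethylbut-3-ynoate | COC(=O)C(C)(C)C#C | starting material
3 | (1Z)-N-hydroxybutanimidoyl chloride | CCC/C(Cl)=N/O | intermediate (not isolated)
4 | butanenitrile oxide | CCCC#[N+][O-] | intermediate (not isolated)
5 | methyl 2-methyl-2-(3-propyl-1,2-oxazol-5-yl)propanoate | CCCc1cc(on1)C(C)(C)C(=O)OC | intermediate
6 | methyl acetate | COC(C)=O | starting material
7 | methyl 4-methyl-3-oxo-4-(3-propyl-1,2-oxazol-5-yl)pentanoate | CCCc1cc(on1)C(C)(C)C(=O)CC(=O)OC | intermediate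
8 | 2,4,6-trimethoxybenzaldehyde | COc1cc(OC)c(C=O)c(OC)c1 | starting material
9 | 2,6-dihydroxy-4-methoxybenzaldehyde | COc1cc(O)c(C=O)c(O)c1 | intermediate
10 | butanoyl chloride | CCCC(Cl)=O | starting material
11 | 3-butanoyl-2,6-dihydroxy-4-methoxybenzaldehyde | CCCC(=O)c1c(OC)cc(O)c(C=O)c1O | intermediate
12 | methyl (2Z)-2-[(3-butanoyl-2,6-dihydroxy-4-methoxyphenyl)methylidene]-4-methyl-3-oxo-4-(3-propyl-1,2-oxazol-5-yl)pentanoate | COC(=O)/C(=C\c1c(O)cc(OC)c(C(=O)CCC)c1O)C(=O)C(C)(C)c1cc(CCC)no1 | intermediate (not isolated)
13 | 6-butanoyl-5-hydroxy-7-methoxy-3-[2-methyl-2-(3-propyl-1,2-oxazol-5-yl)propanoyl]-2H-chromen-2-one | CCCc1cc(on1)C(C)(C)C(=O)C1=Cc2c(O)c(C(=O)CCC)c(OC)cc2OC1=O | intermediate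
14 | 6-butanoyl-5-hydroxy-7-methoxy-3-[2-methyl-2-(3-propyl-1,2-oxazol-5-yl)propanoyl]-3,4-dihydro-2H-chromen-2-one (racemic) | CCCc1cc(on1)C(C)(C)C(=O)C1Cc2c(O)c(C(=O)CCC)c(OC)cc2OC1=O | intermediate (not isolated)
15 | 3-[(4Z)-5-amino-2,2-dimethyl-3-oxooct-4-enoyl]-6-butanoyl-5-hydroxy-7-methoxy-3,4-dihydro-2H-chromen-2-one (racemic) | CCC/C(N)=C/C(=O)C(C)(C)C(=O)C1Cc2c(O)c(C(=O)CCC)c(OC)cc2OC1=O | intermediate (not isolated)
16 | 6-butanoyl-3-(2,2-dimethyl-3,5-dioxooctanoyl)-5-hydroxy-7-methoxy-3,4-dihydro-2H-chromen-2-one (racemic) | CCCC(=O)CC(=O)C(C)(C)C(=O)C1Cc2c(O)c(C(=O)CCC)c(OC)cc2OC1=O | intermediate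
17 | 2-butanoyl-6-[(3-butanoyl-2,6-dihydroxy-4-methoxyphenyl)methyl]-3,5-dihydroxy-4,4-dimethylcyclohexa-2,5-dien-1-one | CCCC(=O)C1=C(O)C(C)(C)C(O)=C(Cc2c(O)cc(OC)c(C(=O)CCC)c2O)C1=O | target

**Totals**

Total step count: 7. Longest linear sequence: 5 steps (steps 1, 2, 5, 6, 7; the arene branch, steps 3, 4, 5, 6, 7, is equally long).

**Steps most likely to fail**

Step 7. What may go wrong: acyl transfer to the enol oxygen instead of the carbon, cleavage of the non-enolisable 1,3-diketone at the quaternary carbon, or base-induced exchange at the methylene bridge after ring closure. The fallback sets out from 10, uses 11 and comes back at 17; the ring is made by dearomatisation instead of folding. Friedel–Crafts acylation of commercial phloroglucinol with 10 (AlCl3, PhNO2) should give 1-(2,4,6-trihydroxyphenyl)butan-1-one F1. Geminal C-methylation (MeI, NaOMe, MeOH) dearomatises it to 2-butanoyl-3,5-dihydroxy-4,4-dimethylcyclohexa-2,5-dien-1-one F2. Organocatalytic reductive alkylation of F2 at its only free ring carbon with aldehyde 11 (Hantzsch ester, L-proline cat., CH2Cl2, rt) should then give 17, the regiochemistry of the bridge being fixed by the aldehyde.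

Step 6. What may go wrong: over-reduction at the aryl ketone, reaction of the newly formed enaminone (through nitrogen or carbon) with the aryl lactone or the neighbouring ketone before it is hydrolysed, or hydrolytic opening and decarboxylation of the β-keto lactone during the acid treatment. The fallback sets out from 7 and comes back at 17; unmasking is moved in front of the union. Hydrogenolysis of 7 (H2, Pd/C, EtOAc) should give methyl (6Z)-7-amino-4,4-dimethyl-3,5-dioxodec-6-enoate F3, which dilute HCl hydrolyses to methyl 4,4-dimethyl-3,5,7-trioxodecanoate F4. Claisen cyclisation of this simple triketo ester (KOt-Bu, THF) forms the same ring bond and gives F2, which is joined to 11 by the reductive alkylation described above to reach 17.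

Step 4. What may go wrong: sluggish substitution on the formyl-deactivated ring, capture of the aldehyde by the acid chloride–Lewis acid pair, or chelation-assisted loss of the methyl ether next to the new ketone. The fallback sets out from 9 and comes back at 11. Selective mono-O-acylation of 9 with 10 (Et3N, CH2Cl2, 0 °C) should give 2-formyl-3-hydroxy-5-methoxyphenyl butanoate F5. A photo-Fries rearrangement (hν 254 nm, MeCN) then moves the acyl group to carbon without any Lewis acid; ortho and para migration lead to the same compound 11 because of the symmetry of the ring.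

Further compounds
F1 | step 7 | 1-(2,4,6-trihydroxyphenyl)butan-1-one | CCCC(=O)c1c(O)cc(O)cc1O
F2 | step 7 | 2-butanoyl-3,5-dihydroxy-4,4-dimethylcyclohexa-2,5-dien-1-one | CCCC(=O)C1=C(O)C(C)(C)C(O)=CC1=O
F3 | step 6 | methyl (6Z)-7-amino-4,4-dimethyl-3,5-dioxodec-6-enoate | CCC/C(N)=C/C(=O)C(C)(C)C(=O)CC(=O)OC
F4 | step 6 | methyl 4,4-dimethyl-3,5,7-trioxodecanoate | CCCC(=O)CC(=O)C(C)(C)C(=O)CC(=O)OC
F5 | step 4 | 2-formyl-3-hydroxy-5-methoxyphenyl butanoate | CCCC(=O)Oc1cc(OC)cc(O)c1C=O
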